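**Strategy.** The 1,2-dioxane is traced back to a C8 hydroperoxide (H2O2 opening of a 7,8-epoxide) that displaces a C11 chloride, so the 14-membered carbocycle needs an E-C7=C8 olefin and a C11 carbinol separated by the C9–C10 ethano bridge that both rings share. This bridge is excised as ethylene: a zirconocene–ethylene complex couples 1-trimethylsilylpropyne (C7, C8, C19) and formaldehyde (C11) in one pot, forming C8–C9 and C10–C11 and fixing the olefin geometry. The precursor is simply Cp2ZrEt2, the silylalkyne and CH2O. The derived aldehyde is joined to a cis-α-methylene-lactone vinyl iodide by an asymmetric Ni/Cr coupling, and a B-alkyl Suzuki coupling closes the ring.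

Key step: step 8

Remark: atoms are labelled by cembrane numbering (ring C1–C14, lactone carbons C15–C17, methyl groups C18–C20); the ligand enantiomers in steps 5 and 10 are taken as those that deliver the configurations stated.

Step 1
Reactants: 1 3-(tert-butyldimethylsilyloxy)propanal; 2 methyl acrylate
Product: 3 methyl 5-(tert-butyldimethylsilyloxy)-3-hydroxy-2-methylidenepentanoate (racemic)
Conditions: DABCO (0.5 equiv), MeOH, rt
Reagents that add atoms: none
Why: Morita–Baylis–Hillman reaction, in which DABCO adds to the acrylate and the resulting ammonium enolate adds to the unhindered aldehyde, the racemic carbinol centre being erased in step 2.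

Step 2
Reactants: 3 methyl 5-(tert-butyldimethylsilyloxy)-3-hydroxy-2-methylidenepentanoate
Product: 4 methyl (2Z)-2-(bromomethyl)-5-(tert-butyldimethylsilyloxy)pent-2-enoate
Conditions: NBS, Me2S, CH2Cl2, 0 °C → rt
Reagents that add atoms: N-bromosuccinimide, O=C1CCC(=O)N1Br
Why: Corey–Kim-type bromination of a Morita–Baylis–Hillman adduct, in which the alcohol is activated as an alkoxysulfonium ion and bromide attacks in an SN2′ sense to give the thermodynamically favoured Z allylic bromide.

Step 3
Reactants: 5 (2E)-3-methylpent-2-en-4-yn-1-ol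
Product: 6 (2E)-3-methylpenta-2,4-dien-1-ol
Conditions: H2 (1 atm), Pd/CaCO3 poisoned with Pb(OAc)2 (Lindlar catalyst), quinoline, MeOH, rt
Reagents that add atoms: none
Why: Lindlar semihydrogenation should stop at the vinyl group because the poisoned palladium surface binds the terminal alkyne far more strongly than the diene, and the E olefin is not touched.

Step 4
Reactants: 6 (2E)-3-methylpenta-2,4-dien-1-ol
Product: 7 (2E)-3-methylpenta-2,4-dienal
Conditions: MnO2, CH2Cl2, rt; solution used directly
Reagents that add atoms: none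
Why: Allylic oxidation with activated MnO2 is selective for allylic alcohols and should give the dienal without E/Z isomerisation.

Step 5
Reactants: 4 methyl (2Z)-2-(bromomethyl)-5-(tert-butyldimethylsilyloxy)pent-2-enoate; 7 (2E)-3-methylpenta-2,4-dienal
Product: 10 (4S,5S)-4-(2-hydroxyethyl)-3-methylidene-5-[(1E)-2-methylbuta-1,3-dien-1-yl]oxolan-2-one, via bis-silyl ether adduct 8 (not isolated), via dihydroxy ester 9 (not isolated)
Conditions: CrCl2 (10 mol%), chiral 1,8-bis(oxazolinyl)carbazole ligand (12 mol%), Mn (2 equiv), Me3SiCl, i-Pr2NEt (cat.), THF, rt; then HF·pyridine, THF, 0 °C → rt; PPTS (cat.), CH2Cl2, rt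
Reagents that add atoms: none
Why: Catalytic asymmetric Nozaki–Hiyama-type 2-(alkoxycarbonyl)allylation, in which the γ-substituted allylchromium species from 4 adds to the aldehyde through a closed chair-like transition state that places C14 and the dienyl group syn while the chiral ligand selects the aldehyde face (C1 and C2 both S), and fluoride/acid work-up strips both silyl groups so that the cis γ-hydroxy ester lactonises.

Step 6
Reactants: 10 (4S,5S)-4-(2-hydroxyethyl)-3-methylidene-5-[(1E)-2-methylbuta-1,3-dien-1-yl]oxolan-2-one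
Product: 11 (4S,5S)-3-methylidene-5-[(1E)-2-methylbuta-1,3-dien-1-yl]-4-(2-oxoethyl)oxolan-2-one
Conditions: Dess–Martin periodinane, NaHCO3, CH2Cl2, 0 °C → rt
Reagents that add atoms: none
Why: Dess–Martin oxidation converts the primary alcohol into the C13 aldehyde under buffered, non-basic conditions that spare the α-methylene lactone and the dienyl ester.

Step 7
Reactants: 11 (4S,5S)-3-methylidene-5-[(1E)-2-methylbuta-1,3-dien-1-yl]-4-(2-oxoethyl)oxolan-2-one; 12 ethyltriphenylphosphonium iodide
Product: 16 (4S,5S)-4-[(2Z)-3-iodobut-2-en-1-yl]-3-methylidene-5-[(1E)-2-methylbuta-1,3-dien-1-yl]oxolan-2-one, via ethylidene ylide 13 (not isolated), via iodoethylphosphonium iodide 14 (not isolated), via iodo ylide 15 (not isolated)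
Conditions: 12, n-BuLi, THF, rt; I2, −78 °C; NaN(SiMe3)2, −20 °C; then 11, −78 °C
Reagents that add atoms: iodine, II
Why: Stork–Zhao olefination, in which the α-iodo ylide adds to the aldehyde under kinetic control through the cis-oxaphosphetane and gives the (Z)-2-iodoalkene that fixes the later Z geometry of C12=C13.

Step 8
Reactants: 17 ethylmagnesium bromide; 18 1-(trimethylsilyl)propyne; 19 formaldehyde (monomer from cracked paraformaldehyde)
Product: 24 (4E)-4-methyl-5-(trimethylsilyl)pent-4-en-1-ol, via diethylzirconocene 20 (not isolated), via zirconocene–ethylene complex 21 (not isolated), via zirconacyclopentene 22 (not isolated), via oxazirconacycloheptene 23 (not isolated)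
Conditions: Cp2ZrCl2 (1 equiv), 17 (2 equiv), THF, −78 °C; 18, −78 → 0 °C; 19, −40 → 0 °C; 1 M HCl
Reagents that add atoms: none
Why: Diethylzirconocene loses ethane by β-hydrogen abstraction to give the zirconocene–ethylene complex, which couples oxidatively with the silylalkyne to the zirconacyclopentene (C8–C9 bond), and formaldehyde then inserts into the more nucleophilic Zr–C(sp3) bond (C10–C11 bond) before acid cleaves the Zr–O and Zr–C(sp2) bonds. The closest known reaction type is the zirconocene-mediated three-component coupling of an alkyne, ethylene and an aldehyde through a zirconacyclopentene. No ring of the target is closed here; the transient five-membered zirconacycle forms by oxidative cyclometalation and the seven-membered oxazirconacycle by 1,2-insertion, and both are opened on work-up. No stereocentre is created, but the E geometry of the future C7=C8 olefin follows from syn carbometalation inside the metallacycle and protonolysis of the vinyl–zirconium bond with retention. The step needs regiocontrol (ethylene carbon on the methyl-bearing alkyne carbon), secured by the strong preference of the silyl group for the position next to zirconium, and insertion instead of extrusion of ethylene by β,β′ C–C cleavage, secured by the very electrophilic formaldehyde at low temperature.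

Step 9
Reactants: 24 (4E)-4-methyl-5-(trimethylsilyl)pent-4-en-1-ol
Product: 25 (4E)-4-methyl-5-(trimethylsilyl)pent-4-enal
Conditions: Dess–Martin periodinane, NaHCO3, CH2Cl2, rt
Reagents that add atoms: none
Why: Dess–Martin oxidation gives the C11 aldehyde under neutral conditions that do not protodesilylate the vinylsilane.

Step 10
Reactants: 16 (4S,5S)-4-[(2Z)-3-iodobut-2-en-1-yl]-3-methylidene-5-[(1E)-2-methylbuta-1,3-dien-1-yl]oxolan-2-one; 25 (4E)-4-methyl-5-(trimethylsilyl)pent-4-enal
Product: 27 (4S,5S)-4-[(2Z,4S,7E)-4-hydroxy-3,7-dimethyl-8-(trimethylsilyl)octa-2,7-dien-1-yl]-3-methylidene-5-[(1E)-2-methylbuta-1,3-dien-1-yl]oxolan-2-one, via trimethylsilyl ether 26 (not isolated)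
Conditions: CrCl2 (10 mol%), chiral oxazoline–sulfonamide ligand (11 mol%), NiCl2(dmp) (2 mol%, dmp = 2,9-dimethyl-1,10-phenanthroline), Mn (2 equiv), LiCl, Me3SiCl, MeCN, rt; then 1 M HCl, THF
Reagents that add atoms: none
Why: Catalytic asymmetric Nozaki–Hiyama–Kishi coupling, in which nickel inserts into the C12–I bond with retention of the Z geometry, the alkenyl group passes to chromium and adds to the aldehyde inside the chiral ligand sphere so that C11 is set S under ligand control, while manganese and Me3SiCl turn the chromium over.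

Step 11
Reactants: 27 (the C7 vinylsilane)
Product: 28 (4S,5S)-4-[(2Z,4S,7E)-4-hydroxy-8-iodo-3,7-dimethylocta-2,7-dien-1-yl]-3-methylidene-5-[(1E)-2-methylbuta-1,3-dien-1-yl]oxolan-2-one
Conditions: N-iodosuccinimide, MeCN/ClCH2CN (4:1), 0 °C, dark
Reagents that add atoms: N-iodosuccinimide, O=C1CCC(=O)N1I
Why: Ipso-iododesilylation, in which iodonium attacks the silicon-bearing C7 to give a tertiary β-silyl cation at C8 and loss of silicon returns the olefin with retention of the E geometry, a pathway expected to outrun reversible iodonium formation at the other olefins.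

Step 12
Reactants: 28 (the C7 vinyl iodide with the C5=C6 vinyl terminus)
Product: 30 (1S,2S,3E,7E,11S,12Z)-11-hydroxycembra-3,7,12,15(17)-tetraen-16,2-olide, via alkylborane 29 (not isolated)
Conditions: 9-BBN (2.5 equiv), THF, 0 °C → rt; then Pd(dppf)Cl2 (20 mol%), AsPh3, Cs2CO3, DMF/THF/H2O, 0.002 M, rt → 45 °C
Reagents that add atoms: none
Why: B-alkyl Suzuki–Miyaura macrocyclisation, in which 9-BBN adds to the terminal C5=C6 bond of the diene with boron on C6 and palladium-catalysed coupling of this carbonate-activated borane with the C7 iodide under high dilution forms C6–C7 with retention of the E olefin and closes the 14-membered ring without touching a stereocentre.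

Step 13
Reactants: 30 (1S,2S,3E,7E,11S,12Z)-11-hydroxycembra-3,7,12,15(17)-tetraen-16,2-olide
Product: 31 (1S,2S,3E,7E,11R,12Z)-11-chlorocembra-3,7,12,15(17)-tetraen-16,2-olide
Conditions: PPh3, (Cl3C)2CO, CH2Cl2, −20 → 0 °C
Reagents that add atoms: hexachloroacetone, ClC(Cl)(Cl)C(=O)C(Cl)(Cl)Cl
Why: Chlorination of an allylic alcohol with PPh3/hexachloroacetone runs through the alkoxyphosphonium chloride, which chloride opens by SN2 with inversion (11S to 11R) under neutral, cold conditions that suppress allylic transposition and leave the Z olefin intact.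

Step 14
Reactants: 31 (1S,2S,3E,7E,11R,12Z)-11-chlorocembra-3,7,12,15(17)-tetraen-16,2-olide
Product: 32 (1S,2S,3E,7S,8S,11R,12Z)-11-chloro-7,8-epoxycembra-3,12,15(17)-trien-16,2-olide
Conditions: L-fructose-derived ketone catalyst (ent-Shi ketone, 30 mol%), KHSO5 (as 2KHSO5·KHSO4·K2SO4), K2CO3, Bu4NHSO4, MeCN/(MeO)2CH2/aq. Na2B4O7–EDTA buffer, 0 °C
Reagents that add atoms: potassium peroxymonosulfate, [K+].[O-]S(=O)(=O)OO
Why: Shi epoxidation, in which the chiral dioxirane attacks the most electron-rich olefin, the unactivated E-trisubstituted C7=C8 (C3=C4 and C12=C13 are deactivated by allylic oxygen and chlorine, C15=C17 by conjugation), through a spiro transition state, the L-fructose-derived catalyst giving the 7S,8S epoxide by catalyst control.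

Step 15
Reactants: 32 (1S,2S,3E,7S,8S,11R,12Z)-11-chloro-7,8-epoxycembra-3,12,15(17)-trien-16,2-olide
Product: 33 (1S,2S,3E,7S,8R,11R,12Z)-11-chloro-8-hydroperoxy-7-hydroxycembra-3,12,15(17)-trien-16,2-olide
Conditions: anhydrous H2O2 in Et2O, H3PMo12O40 (5 mol%), rt
Reagents that add atoms: hydrogen peroxide, OO
Why: Acid-catalysed perhydrolysis of a trisubstituted epoxide, in which the heteropolyacid activates the oxirane and H2O2 attacks the tertiary C8 with inversion (8S to 8R) while the C7 oxygen stays as the 7S hydroxyl.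

Step 16
Reactants: 33 (1S,2S,3E,7S,8R,11R,12Z)-11-chloro-8-hydroperoxy-7-hydroxycembra-3,12,15(17)-trien-16,2-olide
Product: 34 (1S,2S,3E,7S,8R,11S,12Z)-8,11-epidioxy-7-hydroxycembra-3,12,15(17)-trien-16,2-olide
Conditions: Cs2CO3, DMF, 0.005 M, 0 °C
Reagents that add atoms: none
Why: Intramolecular alkylation of a hydroperoxide (6-exo-tet SN2), in which the peroxide anion, far more acidic and nucleophilic than the C7 hydroxyl, displaces the allylic chloride with inversion (11R to 11S) and closes the cis-bridged 1,2-dioxane.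

Step 17
Reactants: 34 (1S,2S,3E,7S,8R,11S,12Z)-8,11-epidioxy-7-hydroxycembra-3,12,15(17)-trien-16,2-olide
Product: 35 denticulatolide
Conditions: Ac2O, pyridine, DMAP (cat.), CH2Cl2, 0 °C → rt
Reagents that add atoms: acetic anhydride, CC(=O)OC(C)=O
Why: DMAP-catalysed acetylation of the only hydroxyl should give the acetate without affecting the dialkyl peroxide, the α-methylene lactone or any stereocentre.

**Compound list**

1 | 3-(tert-butyldimethylsilyloxy)propanal | O=CCCO[Si](C)(C)C(C)(C)C | starting material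
2 | methyl acrylate | C=CC(=O)OC | starting material
3 | methyl 5-(tert-butyldimethylsilyloxy)-3-hydroxy-2-methylidenepentanoate (racemic) | C=C(C(=O)OC)C(O)CCO[Si](C)(C)C(C)(C)C | intermediate
4 | methyl (2Z)-2-(bromomethyl)-5-(tert-butyldimethylsilyloxy)pent-2-enoate | BrC/C(C(=O)OC)=C\CCO[Si](C)(C)C(C)(C)C | intermediate
5 | (2E)-3-methylpent-2-en-4-yn-1-ol | OC/C=C(\C)C#C | starting material
6 | (2E)-3-methylpenta-2,4-dien-1-ol | OC/C=C(\C)C=C | intermediate
7 | (2E)-3-methylpenta-2,4-dienal | O=C/C=C(\C)C=C | intermediate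
8 | methyl (3S,4S,5E)-3-[2-(tert-butyldimethylsilyloxy)ethyl]-6-methyl-2-methylidene-4-(trimethylsilyloxy)octa-5,7-dienoate | C=C(C(=O)OC)[C@H](CCO[Si](C)(C)C(C)(C)C)[C@@H](O[Si](C)(C)C)/C=C(\C)C=C | intermediate (not isolated)
9 | methyl (3S,4S,5E)-4-hydroxy-3-(2-hydroxyethyl)-6-methyl-2-methylideneocta-5,7-dienoate | C=C(C(=O)OC)[C@H](CCO)[C@@H](O)/C=C(\C)C=C | intermediate (not isolated)
10 | (4S,5S)-4-(2-hydroxyethyl)-3-methylidene-5-[(1E)-2-methylbuta-1,3-dien-1-yl]oxolan-2-one | C=C1C(=O)O[C@@H](/C=C(\C)C=C)[C@H]1CCO | intermediate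
11 | (4S,5S)-3-methylidene-5-[(1E)-2-methylbuta-1,3-dien-1-yl]-4-(2-oxoethyl)oxolan-2-one | C=C1C(=O)O[C@@H](/C=C(\C)C=C)[C@H]1CC=O | intermediate
12 | ethyltriphenylphosphonium iodide | CC[P+](c1ccccc1)(c1ccccc1)c1ccccc1.[I-] | starting material
13 | ethylidenetriphenylphosphorane | CC=P(c1ccccc1)(c1ccccc1)c1ccccc1 | intermediate (not isolated)
14 | (1-iodoethyl)triphenylphosphonium iodide | CC(I)[P+](c1ccccc1)(c1ccccc1)c1ccccc1.[I-] | intermediate (not isolated)
15 | (1-iodoethylidene)triphenylphosphorane | CC(I)=P(c1ccccc1)(c1ccccc1)c1ccccc1 | intermediate (not isolated)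
16 | (4S,5S)-4-[(2Z)-3-iodobut-2-en-1-yl]-3-methylidene-5-[(1E)-2-methylbuta-1,3-dien-1-yl]oxolan-2-one | C=C1C(=O)O[C@@H](/C=C(\C)C=C)[C@H]1C/C=C(/C)I | intermediate
17 | ethylmagnesium bromide | CC[Mg]Br | starting material
18 | 1-(trimethylsilyl)propyne | CC#C[Si](C)(C)C | starting material
19 | formaldehyde (from paraformaldehyde) | C=O | starting material
20 | diethylzirconocene, Cp2ZrEt2 | CC[Zr+2]CC.[cH-]1cccc1.[cH-]1cccc1 | intermediate (not isolated)
21 | zirconocene–ethylene complex, Cp2Zr(C2H4), drawn as the zirconacyclopropane | C1C[Zr+2]1.[cH-]1cccc1.[cH-]1cccc1 | intermediate (not isolated)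
22 | 1,1-bis(cyclopentadienyl)-3-methyl-2-(trimethylsilyl)-1-zirconacyclopent-2-ene | CC1=C([Si](C)(C)C)[Zr+2]CC1.[cH-]1cccc1.[cH-]1cccc1 | intermediate (not isolated)
23 | 2,2-bis(cyclopentadienyl)-4-methyl-3-(trimethylsilyl)-1-oxa-2-zirconacyclohept-3-ene | CC1=C([Si](C)(C)C)[Zr+2]OCCC1.[cH-]1cccc1.[cH-]1cccc1 | intermediate (not isolated)
24 | (4E)-4-methyl-5-(trimethylsilyl)pent-4-en-1-ol | C[Si](C)(C)/C=C(\C)CCCO | intermediate
25 | (4E)-4-methyl-5-(trimethylsilyl)pent-4-enal | C[Si](C)(C)/C=C(\C)CCC=O | intermediate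
26 | trimethylsilyl ether of 27 (11S) | C=C1C(=O)O[C@@H](/C=C(\C)C=C)[C@H]1C/C=C(/C)[C@@H](O[Si](C)(C)C)CC/C(C)=C/[Si](C)(C)C | intermediate (not isolated)
27 | (4S,5S)-4-[(2Z,4S,7E)-4-hydroxy-3,7-dimethyl-8-(trimethylsilyl)octa-2,7-dien-1-yl]-3-methylidene-5-[(1E)-2-methylbuta-1,3-dien-1-yl]oxolan-2-one | C=C1C(=O)O[C@@H](/C=C(\C)C=C)[C@H]1C/C=C(/C)[C@@H](O)CC/C(C)=C/[Si](C)(C)C | intermediate
28 | (4S,5S)-4-[(2Z,4S,7E)-4-hydroxy-8-iodo-3,7-dimethylocta-2,7-dien-1-yl]-3-methylidene-5-[(1E)-2-methylbuta-1,3-dien-1-yl]oxolan-2-one | C=C1C(=O)O[C@@H](/C=C(\C)C=C)[C@H]1C/C=C(/C)[C@@H](O)CC/C(C)=C/I | intermediate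
29 | C6 B-alkyl-9-borabicyclo[3.3.1]nonane adduct of 28 (C11 hydroxyl transiently borylated) | C=C1C(=O)O[C@@H](/C=C(\C)CCB2C3CCCC2CCC3)[C@H]1C/C=C(/C)[C@@H](O)CC/C(C)=C/I | intermediate (not isolated)
30 | (1S,2S,3E,7E,11S,12Z)-11-hydroxycembra-3,7,12,15(17)-tetraen-16,2-olide | C=C1C(=O)O[C@H]2/C=C(\C)CC/C=C(\C)CC[C@H](O)/C(C)=C\C[C@@H]12 | intermediate
31 | (1S,2S,3E,7E,11R,12Z)-11-chlorocembra-3,7,12,15(17)-tetraen-16,2-olide | C=C1C(=O)O[C@H]2/C=C(\C)CC/C=C(\C)CC[C@@H](Cl)/C(C)=C\C[C@@H]12 | intermediate
32 | (1S,2S,3E,7S,8S,11R,12Z)-11-chloro-7,8-epoxycembra-3,12,15(17)-trien-16,2-olide | C=C1C(=O)O[C@H]2/C=C(\C)CC[C@@H]3O[C@@]3(C)CC[C@@H](Cl)/C(C)=C\C[C@@H]12 | intermediate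
33 | (1S,2S,3E,7S,8R,11R,12Z)-11-chloro-8-hydroperoxy-7-hydroxycembra-3,12,15(17)-trien-16,2-olide | C=C1C(=O)O[C@H]2/C=C(\C)CC[C@H](O)[C@](C)(OO)CC[C@@H](Cl)/C(C)=C\C[C@@H]12 | intermediate
34 | (1S,2S,3E,7S,8R,11S,12Z)-8,11-epidioxy-7-hydroxycembra-3,12,15(17)-trien-16,2-olide | C=C1C(=O)O[C@H]2/C=C(\C)CC[C@H](O)[C@@]3(C)CC[C@H](OO3)/C(C)=C\C[C@@H]12 | intermediate
35 | denticulatolide, (1S,2S,3E,7S,8R,11S,12Z)-7-acetoxy-8,11-epidioxycembra-3,12,15(17)-trien-16,2-olide | C=C1C(=O)O[C@H]2/C=C(\C)CC[C@H](OC(C)=O)[C@@]3(C)CC[C@H](OO3)/C(C)=C\C[C@@H]12 | target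

**Step count.** Total: 17 steps. Longest linear sequence: 13 steps (1, 2, 5, 6, 7, 10–17).

**Steps most likely to fail**

Step 12 (ring-closing B-alkyl Suzuki coupling). Slow transmetalation of the borane at high dilution may be outrun by protodeboronation, by reduction of the α-methylene lactone by excess borane, or by intermolecular coupling to oligomers. The fallback sets out from 28 and replaces the borane by a preformed primary alkylzinc reagent (Negishi ring closure). Hydroboration of 28 with 9-BBN and oxidative work-up (NaBO3) should give the diol (4S,5S)-5-[(1E)-4-hydroxy-2-methylbut-1-en-1-yl]-4-[(2Z,4S,7E)-4-hydroxy-8-iodo-3,7-dimethylocta-2,7-dien-1-yl]-3-methylideneoxolan-2-one F1. Iodination of its primary hydroxyl in preference to the hindered secondary one (I2, PPh3, imidazole, −20 °C) should give the primary alkyl iodide F2. Zinc insertion into the alkyl C–I bond only (Zn, LiCl, THF) should give the alkylzinc iodide F3, which Pd(OAc)2/SPhos under high dilution should close, returning to the route at 30.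

Step 16 (peroxide ring closure). Elimination of HCl, ionisation at C11 with loss of configuration, or base-induced fragmentation of the β-hydroxy hydroperoxide may outpace the 6-exo-tet displacement. The fallback sets out from 31 and reverses the roles of the two carbons, so that a C11 hydroperoxide opens the epoxide. Silver-assisted perhydrolysis of 31 (anhydrous H2O2, AgOCOCF3, Et2O, 0 °C) should give, with inversion, the allylic hydroperoxide (1S,2S,3E,7E,11S,12Z)-11-hydroperoxycembra-3,7,12,15(17)-tetraen-16,2-olide F4. Protection with 2-methoxypropene (PPTS) should give the 2-methoxyprop-2-yl peroxide F5, which tolerates the buffered Shi epoxidation (same catalyst as step 14) to the 7S,8S-epoxy peroxyketal F6. Camphorsulfonic acid in wet CH2Cl2 should then release the hydroperoxide, which opens the epoxide at C8 with inversion, returning to the route at 34.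

Step 5 (asymmetric chromium allylation and lactonisation). Poor facial selectivity with the conjugated dienal, erosion of syn selectivity, or ionisation of the dienyl carbinol during the acidic work-up may lower the optical and diastereomeric purity. The fallback sets out from 4 and replaces the allylchromium by an allylboronate. Palladium-catalysed borylation of 4 (B2pin2, Pd2(dba)3, DMSO, rt) should give methyl (2E)-5-(tert-butyldimethylsilyloxy)-2-[(4,4,5,5-tetramethyl-1,3,2-dioxaborolan-2-yl)methyl]pent-2-enoate F7. Its allylboration of 7 under a chiral Brønsted acid (chiral diol·SnCl4, toluene, −78 °C) through a closed chair transition state should give the syn pinacol borate adduct F8, and HF·pyridine then removes boron and silicon and lactonises, returning to the route at 10.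

Further compounds
F1 | step 12 | (4S,5S)-5-[(1E)-4-hydroxy-2-methylbut-1-en-1-yl]-4-[(2Z,4S,7E)-4-hydroxy-8-iodo-3,7-dimethylocta-2,7-dien-1-yl]-3-methylideneoxolan-2-one | C=C1C(=O)O[C@@H](/C=C(\C)CCO)[C@H]1C/C=C(/C)[C@@H](O)CC/C(C)=C/I
F2 | step 12 | (4S,5S)-4-[(2Z,4S,7E)-4-hydroxy-8-iodo-3,7-dimethylocta-2,7-dien-1-yl]-5-[(1E)-4-iodo-2-methylbut-1-en-1-yl]-3-methylideneoxolan-2-one | C=C1C(=O)O[C@@H](/C=C(\C)CCI)[C@H]1C/C=C(/C)[C@@H](O)CC/C(C)=C/I
F3 | step 12 | alkylzinc iodide formed from F2 at C6 | C=C1C(=O)O[C@@H](/C=C(\C)CC[Zn]I)[C@H]1C/C=C(/C)[C@@H](O)CC/C(C)=C/I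
F4 | step 16 | (1S,2S,3E,7E,11S,12Z)-11-hydroperoxycembra-3,7,12,15(17)-tetraen-16,2-olide | C=C1C(=O)O[C@H]2/C=C(\C)CC/C=C(\C)CC[C@H](OO)/C(C)=C\C[C@@H]12
F5 | step 16 | 2-methoxyprop-2-yl peroxide of F4 | C=C1C(=O)O[C@H]2/C=C(\C)CC/C=C(\C)CC[C@H](OOC(C)(C)OC)/C(C)=C\C[C@@H]12
F6 | step 16 | (7S,8S)-7,8-epoxide of F5 | C=C1C(=O)O[C@H]2/C=C(\C)CC[C@@H]3O[C@@]3(C)CC[C@H](OOC(C)(C)OC)/C(C)=C\C[C@@H]12
F7 | step 5 | methyl (2E)-5-(tert-butyldimethylsilyloxy)-2-[(4,4,5,5-tetramethyl-1,3,2-dioxaborolan-2-yl)methyl]pent-2-enoate | CC1(C)OB(C/C(C(=O)OC)=C\CCO[Si](C)(C)C(C)(C)C)OC1(C)C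
F8 | step 5 | methyl (3S,4S,5E)-3-[2-(tert-butyldimethylsilyloxy)ethyl]-6-methyl-2-methylidene-4-[(4,4,5,5-tetramethyl-1,3,2-dioxaborolan-2-yl)oxy]octa-5,7-dienoate | C=C(C(=O)OC)[C@H](CCO[Si](C)(C)C(C)(C)C)[C@@H](OB1OC(C)(C)C(C)(C)O1)/C=C(\C)C=C
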